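**Plan**

1. Retrosynthesis: the side chain is cut at its sp3–sp2 bond C2'–C3' (B-alkyl Suzuki coupling with a Z-iodoalkene); both rings are then cut in one event at C3a–C7a and C6–C7; next C3a–C4 (reverse prenylation of an aldehyde) and the C3a methylene; last C2–C3 (Ireland–Claisen).
2. Enabling feature: ring A is a cyclohexene whose only C=C (C7=C7a) lies between the two cut bonds and is exocyclic to ring B, so C7/C7a map onto a terminal alkyne. C3a, fully substituted and carrying a methyl, is the Markovnikov radical of a C=CH2 group, and C5–C6 are a vinyl group on the gem-dimethyl carbon C4.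
3. Forward: (S)-but-3-yn-2-ol → Z-enynol → ester → Claisen acid (C2 and C3 set) → aldehyde → prenyl adduct → ketone → C=CH2 → radical bicyclisation (ring B by 5-exo-dig, then ring A by 6-endo) → alkyne to vinyl → side chain → acid.
4. Stereochemistry: the bought carbinol centre is relayed by a chair Claisen to C3 and C2; these two centres direct C3a in the radical ring closure. The Z side-chain alkene comes from an anti-carbomagnesiation and is kept in the coupling.

Key step: step 12

Assumption: positions are numbered as in 1H-indene (C2 carboxyl, C3 methyl and side chain, C3a angular methyl, C4 gem-dimethyl, C7=C7a alkene); ring A is the six-membered ring, ring B the five-membered ring; side-chain carbons carry primes.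

**Route**

Step 1
Reactants: 1 (S)-but-3-yn-2-ol
Product: 3 (S)-pent-3-yn-2-ol, via dilithium alkoxide-acetylide 2 (not isolated)
Conditions: n-BuLi (2.1 equiv), THF–DMPU, −78 → 0 °C; MeI (1.0 equiv), 0 °C → rt; H2O
Reagents that add atoms: iodomethane, CI
Why: Acetylide C-alkylation of the O,C-dianion should take place at the more nucleophilic sp carbon, and the carbinol stereocentre is not touched.

Step 2
Reactants: 3 (S)-pent-3-yn-2-ol
Product: 5 (2S,3Z)-4-iodopent-3-en-2-ol, via cyclic vinylalanate 4 (not isolated)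
Conditions: NaAlH2(OCH2CH2OMe)2 (Red-Al), THF, 0 °C → rt; then I2, THF, −78 → 0 °C; aq. Rochelle salt
Reagents that add atoms: iodine, II; sodium bis(2-methoxyethoxy)aluminium dihydride, [Na+].[AlH2-](OCCOC)OCCOC (its atoms stay only in 4)
Why: Hydroxyl-directed trans-hydroalumination of the propargylic alcohol should place aluminium on the distal alkyne carbon inside a five-membered alanate, and iodinolysis with retention gives the iodoalkene with iodine cis to the carbinol carbon.

Step 3
Reactants: 5 (2S,3Z)-4-iodopent-3-en-2-ol; 6 ethynyltrimethylsilane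
Product: 7 (2S,3Z)-4-methyl-6-(trimethylsilyl)hex-3-en-5-yn-2-ol
Conditions: Pd(PPh3)2Cl2 (cat.), CuI (cat.), Et3N, THF, rt
Reagents that add atoms: none
Why: Sonogashira coupling of a vinyl iodide proceeds with retention of alkene geometry and tolerates the free alcohol.

Step 4
Reactants: 7 (2S,3Z)-4-methyl-6-(trimethylsilyl)hex-3-en-5-yn-2-ol; 8 5-(trimethylsilyl)pent-4-ynoic acid
Product: 9 (2S,3Z)-4-methyl-6-(trimethylsilyl)hex-3-en-5-yn-2-yl 5-(trimethylsilyl)pent-4-ynoate
Conditions: DCC, DMAP (cat.), CH2Cl2, 0 °C → rt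
Reagents that add atoms: none
Why: Steglich esterification acylates the secondary allylic alcohol without touching the stereocentre or the alkene geometry.

Step 5
Reactants: 9 (2S,3Z)-4-methyl-6-(trimethylsilyl)hex-3-en-5-yn-2-yl 5-(trimethylsilyl)pent-4-ynoate
Product: 12 (2S,3S,4E)-3-methyl-2-[3-(trimethylsilyl)prop-2-yn-1-yl]-3-[(trimethylsilyl)ethynyl]hex-4-enoic acid, via silyl ketene acetal 10 (not isolated), via trimethylsilyl ester 11 (not isolated)
Conditions: LDA, THF–DMPU (4:1), −78 °C; Me3SiCl, −78 °C → rt, then 50 °C; 1 M HCl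
Reagents that add atoms: chlorotrimethylsilane, C[Si](C)(C)Cl (its atoms stay only in 10 and 11)
Why: Ireland–Claisen rearrangement: the Z(O)-enolate formed in THF–DMPU, the Z-enyne and a chair transition state with the carbinol methyl equatorial (its axial position is blocked by the syn-axial alkynyl group) should transfer the carbinol chirality to the quaternary C-3 and to C-2, placing the carboxyl on the same side as the C-3 methyl in the later ring.

Step 6
Reactants: 12 (2S,3S,4E)-3-methyl-2-[3-(trimethylsilyl)prop-2-yn-1-yl]-3-[(trimethylsilyl)ethynyl]hex-4-enoic acid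
Product: 13 tert-butyl (2S,3S,4E)-3-methyl-2-[3-(trimethylsilyl)prop-2-yn-1-yl]-3-[(trimethylsilyl)ethynyl]hex-4-enoate
Conditions: Cl3CC(=NH)Ot-Bu, BF3·OEt2 (cat.), CH2Cl2–cyclohexane, rt
Reagents that add atoms: tert-butyl 2,2,2-trichloroacetimidate, CC(C)(C)OC(=N)C(Cl)(Cl)Cl
Why: Acid-catalysed O-tert-butylation with the trichloroacetimidate alkylates the carboxyl oxygen, so the hindered environment of the acid does not matter.

Step 7
Reactants: 13 tert-butyl (2S,3S,4E)-3-methyl-2-[3-(trimethylsilyl)prop-2-yn-1-yl]-3-[(trimethylsilyl)ethynyl]hex-4-enoate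
Product: 15 tert-butyl (2S,3S)-3-formyl-3-methyl-5-(trimethylsilyl)-2-[3-(trimethylsilyl)prop-2-yn-1-yl]pent-4-ynoate, via ozonide 14 (not isolated)
Conditions: O3, CH2Cl2, −78 °C (Sudan Red 7B end point); PPh3, −78 °C → rt
Reagents that add atoms: ozone, [O-][O+]=O
Why: Ozonolysis with reductive work-up should cleave the disubstituted alkene far faster than the silyl-capped alkynes and gives a non-enolisable quaternary aldehyde.

Step 8
Reactants: 15 tert-butyl (2S,3S)-3-formyl-3-methyl-5-(trimethylsilyl)-2-[3-(trimethylsilyl)prop-2-yn-1-yl]pent-4-ynoate; 16 1-bromo-3-methylbut-2-ene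
Product: 17 tert-butyl (2S,3S)-3-(1-hydroxy-2,2-dimethylbut-3-en-1-yl)-3-methyl-5-(trimethylsilyl)-2-[3-(trimethylsilyl)prop-2-yn-1-yl]pent-4-ynoate (both carbinol epimers)
Conditions: Zn dust, THF–H2O (NH4Cl buffer), 0 °C → rt
Reagents that add atoms: none
Why: Barbier-type allylation: the allylic zinc reagent reacts at its γ-carbon through a six-membered transition state and so attaches the CMe2–CH=CH2 unit under near-neutral conditions; the new carbinol centre is removed in step 9.

Step 9
Reactants: 17 tert-butyl (2S,3S)-3-(1-hydroxy-2,2-dimethylbut-3-en-1-yl)-3-methyl-5-(trimethylsilyl)-2-[3-(trimethylsilyl)prop-2-yn-1-yl]pent-4-ynoate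
Product: 18 tert-butyl (2S,3S)-3-(2,2-dimethylbut-3-enoyl)-3-methyl-5-(trimethylsilyl)-2-[3-(trimethylsilyl)prop-2-yn-1-yl]pent-4-ynoate
Conditions: Dess–Martin periodinane, CH2Cl2, rt
Reagents that add atoms: none
Why: Dess–Martin oxidation gives a ketone whose two α-carbons are quaternary, so neither enolisation nor alkene migration is possible.

Step 10
Reactants: 18 tert-butyl (2S,3S)-3-(2,2-dimethylbut-3-enoyl)-3-methyl-5-(trimethylsilyl)-2-[3-(trimethylsilyl)prop-2-yn-1-yl]pent-4-ynoate
Product: 20 tert-butyl (2S,3R)-3-(3,3-dimethylpenta-1,4-dien-2-yl)-3-methyl-5-(trimethylsilyl)-2-[3-(trimethylsilyl)prop-2-yn-1-yl]pent-4-ynoate, via β-hydroxysilane 19 (not isolated)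
Conditions: Me3SiCH2Li, CeCl3 (anhydrous), THF, −78 → 0 °C; aq. NH4Cl; crude carbinol, KH, THF, 0 °C
Reagents that add atoms: (trimethylsilyl)methyllithium, [Li]C[Si](C)(C)C (the CH2 stays in 20; the silyl group stays only in 19)
Why: Peterson olefination: the small organocerium reagent should add to the non-enolisable, doubly neopentyl ketone in preference to the tert-butyl ester, and syn-elimination of the potassium alkoxide can only give the C=CH2 group because both neighbours are quaternary.

Step 11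
Reactants: 20 tert-butyl (2S,3R)-3-(3,3-dimethylpenta-1,4-dien-2-yl)-3-methyl-5-(trimethylsilyl)-2-[3-(trimethylsilyl)prop-2-yn-1-yl]pent-4-ynoate
Product: 21 tert-butyl (2S,3S)-3-(3,3-dimethylpenta-1,4-dien-2-yl)-3-methyl-2-(prop-2-yn-1-yl)pent-4-ynoate
Conditions: K2CO3 (cat.), MeOH, rt
Reagents that add atoms: none
Why: Base-catalysed methanolysis of the two C(sp)–Si bonds frees both terminal alkynes and leaves the tert-butyl ester alone.

Step 12
Reactants: 21 tert-butyl (2S,3S)-3-(3,3-dimethylpenta-1,4-dien-2-yl)-3-methyl-2-(prop-2-yn-1-yl)pent-4-ynoate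
Product: 22 tert-butyl (2S,3S,3aS)-3-ethynyl-3,3a,4,4-tetramethyl-2,3,3a,4,5,6-hexahydro-1H-indene-2-carboxylate
Conditions: Mn(dpm)3 (cat.), Ph(i-PrO)SiH2 (slow addition, limiting), t-BuOOH, degassed n-hexane, high dilution, rt
Reagents that add atoms: none
Why: Proposed new method: hydrogen-atom transfer from an in-situ manganese hydride to the CH2 end of the 1,1-disubstituted alkene should give the tertiary C-3a radical (this creates the angular methyl), which adds to the internal carbon of the propargyl alkyne (ring B, bond C3a–C7a); the vinyl radical so formed returns to the vinyl group on C-4 and closes ring A (bond C6–C7), and the secondary C-5 radical is quenched by a second hydrogen-atom transfer. The closest known reaction types are the HAT-initiated reductive radical cyclisation of 1,6-enynes and tin-hydride round-trip enyne cascades; new is their union on a dienediyne that builds three contiguous fully substituted carbons. Ring B closes 5-exo-dig; ring A closes 6-endo-trig, either directly or by 5-exo closure followed by the homoallyl–cyclopropylcarbinyl radical shift, which funnels the primary radical of the strained bicyclo[3.3.0]octene into the secondary radical of the hydrindene when hydrogen donors are scarce. The only new stereocentre, C-3a, is set by substrate control in the 5-exo-dig step: the very bulky CMe2(CH=CH2) group on the radical carbon should turn to the face that carries the rod-like ethynyl on C-3 and the hydrogen on C-2, away from the C-3 methyl and the C-2 ester, so that the two methyls and the ester end up cis. The step needs hydrogen-atom transfer to the C=CH2 group in preference to the neopentyl vinyl group, the alkynes and the trisubstituted alkene of the product, and ring closure faster than reduction or 1,2-vinyl shift of the tertiary radical; this is secured by the faster transfer to an unhindered terminal methylene that gives a tertiary radical, by limiting the silane, by high dilution in a poor hydrogen-donor solvent and by the gem-dialkyl effect on both closures.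

Step 13
Reactants: 22 tert-butyl (2S,3S,3aS)-3-ethynyl-3,3a,4,4-tetramethyl-2,3,3a,4,5,6-hexahydro-1H-indene-2-carboxylate
Product: 23 tert-butyl (2S,3R,3aS)-3-ethenyl-3,3a,4,4-tetramethyl-2,3,3a,4,5,6-hexahydro-1H-indene-2-carboxylate
Conditions: H2 (1 atm), Pd/CaCO3 poisoned with Pb(OAc)2 (Lindlar), quinoline, EtOAc, rt
Reagents that add atoms: none
Why: Lindlar semi-hydrogenation reduces the terminal alkyne to the vinyl group and should leave the hindered trisubstituted ring alkene alone.

Step 14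
Reactants: 24 prop-2-yn-1-ol
Product: 26 (Z)-3-iodo-2-methylprop-2-en-1-ol, via cyclic vinylmagnesium alkoxide 25 (not isolated)
Conditions: MeMgBr (2.5 equiv), CuI (cat.), Et2O–THF, −10 °C → rt; I2, THF, −30 → 0 °C; aq. NH4Cl
Reagents that add atoms: methylmagnesium bromide, C[Mg]Br; iodine, II
Why: Copper-catalysed anti-carbomagnesiation of the propargylic alkoxide delivers methyl to C-2 and magnesium to C-3 within a five-membered chelate, so iodinolysis with retention gives the Z-iodoalkene.

Step 15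
Reactants: 26 (Z)-3-iodo-2-methylprop-2-en-1-ol
Product: 27 (Z)-3-iodo-2-methylprop-2-en-1-yl acetate
Conditions: Ac2O, pyridine, DMAP (cat.), CH2Cl2, 0 °C → rt
Reagents that add atoms: acetic anhydride, CC(=O)OC(C)=O
Why: Standard O-acetylation of a primary alcohol; the vinyl iodide is inert.

Step 16
Reactants: 23 tert-butyl (2S,3R,3aS)-3-ethenyl-3,3a,4,4-tetramethyl-2,3,3a,4,5,6-hexahydro-1H-indene-2-carboxylate; 27 (Z)-3-iodo-2-methylprop-2-en-1-yl acetate
Product: 29 tert-butyl (2S,3R,3aS)-3-[(3Z)-5-(acetyloxy)-4-methylpent-3-en-1-yl]-3,3a,4,4-tetramethyl-2,3,3a,4,5,6-hexahydro-1H-indene-2-carboxylate, via B-alkyl-9-BBN adduct 28 (not isolated)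
Conditions: 9-BBN (dimer), THF, 0 → 50 °C; then 27, Pd(dppf)Cl2 (cat.), AsPh3, K3PO4 (aq.), DMF, rt
Reagents that add atoms: 9-borabicyclo[3.3.1]nonane, B1C2CCCC1CCC2 (its atoms stay only in 28)
Why: Anti-Markovnikov hydroboration of the only unhindered terminal alkene followed by B-alkyl Suzuki–Miyaura coupling joins the sp3 and sp2 carbons with retention of the Z geometry of the iodoalkene.

Step 17
Reactants: 29 tert-butyl (2S,3R,3aS)-3-[(3Z)-5-(acetyloxy)-4-methylpent-3-en-1-yl]-3,3a,4,4-tetramethyl-2,3,3a,4,5,6-hexahydro-1H-indene-2-carboxylate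
Product: 31 (2S,3R,3aS)-3-[(3Z)-5-(acetyloxy)-4-methylpent-3-en-1-yl]-3,3a,4,4-tetramethyl-2,3,3a,4,5,6-hexahydro-1H-indene-2-carboxylic acid, via trimethylsilyl ester 30 (not isolated)
Conditions: Me3SiOTf, 2,6-lutidine, CH2Cl2, 0 °C; then pH 4 aqueous buffer
Reagents that add atoms: trimethylsilyl trifluoromethanesulfonate, C[Si](C)(C)OS(=O)(=O)C(F)(F)F (its atoms stay only in 30)
Why: Silyl-triflate-mediated cleavage of the tert-butyl ester (loss of isobutene) under buffered, non-protic conditions should spare the allylic acetate and both alkenes, and the silyl ester hydrolyses on work-up.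

**Compound list**

1 | (S)-but-3-yn-2-ol | C[C@H](O)C#C | starting material
2 | dilithium alkoxide-acetylide of 1 | C[C@H]([O-])C#[C-].[Li+].[Li+] | intermediate
3 | (S)-pent-3-yn-2-ol | C[C@H](O)C#CC | intermediate
4 | sodium (5S)-2,2-bis(2-methoxyethoxy)-3,5-dimethyl-2,5-dihydro-1,2-oxaluminol-2-uide (cyclic vinylalanate) | C[C@@H]1O[Al-](OCCOC)(OCCOC)C(C)=C1.[Na+] | intermediate
5 | (2S,3Z)-4-iodopent-3-en-2-ol | C[C@H](O)/C=C(/C)I | intermediate
6 | ethynyltrimethylsilane | C#C[Si](C)(C)C | starting material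
7 | (2S,3Z)-4-methyl-6-(trimethylsilyl)hex-3-en-5-yn-2-ol | C[C@H](O)/C=C(/C)C#C[Si](C)(C)C | intermediate
8 | 5-(trimethylsilyl)pent-4-ynoic acid | OC(=O)CCC#C[Si](C)(C)C | starting material
9 | (2S,3Z)-4-methyl-6-(trimethylsilyl)hex-3-en-5-yn-2-yl 5-(trimethylsilyl)pent-4-ynoate | C[C@H](OC(=O)CCC#C[Si](C)(C)C)/C=C(/C)C#C[Si](C)(C)C | intermediate
10 | (Z)-O-trimethylsilyl ketene acetal of 9 | C[C@H](O/C(O[Si](C)(C)C)=C/CC#C[Si](C)(C)C)/C=C(/C)C#C[Si](C)(C)C | intermediate
11 | trimethylsilyl ester of 12 | C[Si](C)(C)C#C[C@](/C=C/C)(C)[C@@H](C(=O)O[Si](C)(C)C)CC#C[Si](C)(C)C | intermediate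
12 | (2S,3S,4E)-3-methyl-2-[3-(trimethylsilyl)prop-2-yn-1-yl]-3-[(trimethylsilyl)ethynyl]hex-4-enoic acid | C[Si](C)(C)C#C[C@](/C=C/C)(C)[C@@H](C(=O)O)CC#C[Si](C)(C)C | intermediate
13 | tert-butyl (2S,3S,4E)-3-methyl-2-[3-(trimethylsilyl)prop-2-yn-1-yl]-3-[(trimethylsilyl)ethynyl]hex-4-enoate | C[Si](C)(C)C#C[C@](/C=C/C)(C)[C@@H](C(=O)OC(C)(C)C)CC#C[Si](C)(C)C | intermediate
14 | secondary ozonide (1,2,4-trioxolane) of 13 | C[Si](C)(C)C#C[C@](C1OOC(C)O1)(C)[C@@H](C(=O)OC(C)(C)C)CC#C[Si](C)(C)C | intermediate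
15 | tert-butyl (2S,3S)-3-formyl-3-methyl-5-(trimethylsilyl)-2-[3-(trimethylsilyl)prop-2-yn-1-yl]pent-4-ynoate | C[Si](C)(C)C#C[C@](C=O)(C)[C@@H](C(=O)OC(C)(C)C)CC#C[Si](C)(C)C | intermediate
16 | 1-bromo-3-methylbut-2-ene (prenyl bromide) | CC(C)=CCBr | starting material
17 | tert-butyl (2S,3S)-3-(1-hydroxy-2,2-dimethylbut-3-en-1-yl)-3-methyl-5-(trimethylsilyl)-2-[3-(trimethylsilyl)prop-2-yn-1-yl]pent-4-ynoate (both carbinol epimers) | C[Si](C)(C)C#C[C@](C(O)C(C)(C)C=C)(C)[C@@H](C(=O)OC(C)(C)C)CC#C[Si](C)(C)C | intermediate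
18 | tert-butyl (2S,3S)-3-(2,2-dimethylbut-3-enoyl)-3-methyl-5-(trimethylsilyl)-2-[3-(trimethylsilyl)prop-2-yn-1-yl]pent-4-ynoate | C[Si](C)(C)C#C[C@](C(=O)C(C)(C)C=C)(C)[C@@H](C(=O)OC(C)(C)C)CC#C[Si](C)(C)C | intermediate
19 | tert-butyl (2S,3S)-3-[2-hydroxy-3,3-dimethyl-1-(trimethylsilyl)pent-4-en-2-yl]-3-methyl-5-(trimethylsilyl)-2-[3-(trimethylsilyl)prop-2-yn-1-yl]pent-4-ynoate (both carbinol epimers) | C[Si](C)(C)C#C[C@](C(O)(C[Si](C)(C)C)C(C)(C)C=C)(C)[C@@H](C(=O)OC(C)(C)C)CC#C[Si](C)(C)C | intermediate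
20 | tert-butyl (2S,3R)-3-(3,3-dimethylpenta-1,4-dien-2-yl)-3-methyl-5-(trimethylsilyl)-2-[3-(trimethylsilyl)prop-2-yn-1-yl]pent-4-ynoate | C[Si](C)(C)C#C[C@](C(=C)C(C)(C)C=C)(C)[C@@H](C(=O)OC(C)(C)C)CC#C[Si](C)(C)C | intermediate
21 | tert-butyl (2S,3S)-3-(3,3-dimethylpenta-1,4-dien-2-yl)-3-methyl-2-(prop-2-yn-1-yl)pent-4-ynoate | C#C[C@](C(=C)C(C)(C)C=C)(C)[C@@H](C(=O)OC(C)(C)C)CC#C | intermediate
22 | tert-butyl (2S,3S,3aS)-3-ethynyl-3,3a,4,4-tetramethyl-2,3,3a,4,5,6-hexahydro-1H-indene-2-carboxylate | C#C[C@]1(C)[C@@H](C(=O)OC(C)(C)C)CC2=CCCC(C)(C)[C@@]21C | intermediate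
23 | tert-butyl (2S,3R,3aS)-3-ethenyl-3,3a,4,4-tetramethyl-2,3,3a,4,5,6-hexahydro-1H-indene-2-carboxylate | C=C[C@]1(C)[C@@H](C(=O)OC(C)(C)C)CC2=CCCC(C)(C)[C@@]21C | intermediate
24 | prop-2-yn-1-ol | OCC#C | starting material
25 | 3-methyl-2,5-dihydro-1,2-oxamagnesole (cyclic Z-vinylmagnesium alkoxide) | CC1=C[Mg]OC1 | intermediate
26 | (Z)-3-iodo-2-methylprop-2-en-1-ol | OC/C(C)=C\I | intermediate
27 | (Z)-3-iodo-2-methylprop-2-en-1-yl acetate | CC(=O)OC/C(C)=C\I | intermediate
28 | B-alkyl-9-BBN adduct of 23 (boron on the terminal carbon of the former vinyl group) | C1CC2CCCC(C1)B2CC[C@]3(C)[C@@H](C(=O)OC(C)(C)C)CC4=CCCC(C)(C)[C@@]43C | intermediate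
29 | tert-butyl (2S,3R,3aS)-3-[(3Z)-5-(acetyloxy)-4-methylpent-3-en-1-yl]-3,3a,4,4-tetramethyl-2,3,3a,4,5,6-hexahydro-1H-indene-2-carboxylate | CC(=O)OC/C(C)=C\CC[C@]1(C)[C@@H](C(=O)OC(C)(C)C)CC2=CCCC(C)(C)[C@@]21C | intermediate
30 | trimethylsilyl ester of 31 | CC(=O)OC/C(C)=C\CC[C@]1(C)[C@@H](C(=O)O[Si](C)(C)C)CC2=CCCC(C)(C)[C@@]21C | intermediate
31 | (2S,3R,3aS)-3-[(3Z)-5-(acetyloxy)-4-methylpent-3-en-1-yl]-3,3a,4,4-tetramethyl-2,3,3a,4,5,6-hexahydro-1H-indene-2-carboxylic acid | CC(=O)OC/C(C)=C\CC[C@]1(C)[C@@H](C(=O)O)CC2=CCCC(C)(C)[C@@]21C | target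

**Step count and risks**

Total steps: 17. Longest linear sequence: 15 steps (steps 1 to 13, then 16 and 17).

Steps most likely to fail:

Step 12 (Proposed new method). The vinyl radical may take up a hydrogen atom before ring A closes, the tertiary radical may be reduced or suffer a 1,2-vinyl shift before ring B closes, or the product alkene may be reduced further. The fallback builds the rings one after the other with known reaction types and sets out from 20. A HAT-initiated reductive 5-exo-dig cyclisation of the 1,6-enyne onto the silylalkyne (Fe(acac)3, PhSiH3, EtOH) should close ring B only and give tert-butyl 2,3-dimethyl-3-(2-methylbut-3-en-2-yl)-2-[(trimethylsilyl)ethynyl]-4-[(Z)-(trimethylsilyl)methylidene]cyclopentane-1-carboxylate F1; here hydrogen capture by the silyl-substituted vinyl radical is wanted and should occur on the side away from the quaternary centre. Iododesilylation with N-iodosuccinimide (retention) gives the (Z)-iodomethylidene compound F2. Hydroboration of the vinyl group with 9-BBN gives the B-alkyl-9-BBN adduct F3, and an intramolecular B-alkyl Suzuki–Miyaura coupling (Pd(dppf)Cl2, AsPh3, Cs2CO3, DMF–THF–H2O) closes ring A to tert-butyl 3,3a,4,4-tetramethyl-3-[(trimethylsilyl)ethynyl]-2,3,3a,4,5,6-hexahydro-1H-indene-2-carboxylate F4. K2CO3 in MeOH then removes the silyl group, and the route is rejoined at 22.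

Step 10. The hindered tertiary homoallylic alkoxide may lose its prenyl unit by retro-allylation, or C-2 may epimerise during the potassium hydride elimination. The fallback sets out from 18 and uses a non-basic gem-dimetallic methylenation (Zn, CH2Br2, TiCl4, THF–CH2Cl2, rt), which converts the ketone directly into 20; it makes no new compound (F0) and rejoins the route at 20.

Step 16. The allylic acetate may be lost by hydrolysis or by ionisation at zerovalent palladium, and transmetalation of the hindered alkylborane may be slow under aqueous base. The fallback sets out from 23. Hydroboration with 9-BBN followed by oxidation (NaBO3, THF–H2O) gives tert-butyl (2S,3R,3aS)-3-(2-hydroxyethyl)-3,3a,4,4-tetramethyl-2,3,3a,4,5,6-hexahydro-1H-indene-2-carboxylate F5. I2, PPh3 and imidazole give the 2-iodoethyl compound F6. Zinc insertion (Zn dust, LiCl, THF) gives the alkylzinc iodide F7, and a base-free Negishi coupling with 27 (Pd(PPh3)4, THF, rt) gives 29, where the route is rejoined.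

Further compounds
F1 | step 12 | tert-butyl 2,3-dimethyl-3-(2-methylbut-3-en-2-yl)-2-[(trimethylsilyl)ethynyl]-4-[(Z)-(trimethylsilyl)methylidene]cyclopentane-1-carboxylate (ring stereocentres as in 22) | C[Si](C)(C)C#C[C@]1(C)[C@@H](C(=O)OC(C)(C)C)C/C(=C/[Si](C)(C)C)[C@]1(C)C(C)(C)C=C
F2 | step 12 | tert-butyl 4-[(Z)-iodomethylidene]-2,3-dimethyl-3-(2-methylbut-3-en-2-yl)-2-[(trimethylsilyl)ethynyl]cyclopentane-1-carboxylate (ring stereocentres as in 22) | C[Si](C)(C)C#C[C@]1(C)[C@@H](C(=O)OC(C)(C)C)C/C(=C/I)[C@]1(C)C(C)(C)C=C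
F3 | step 12 | B-alkyl-9-BBN adduct of F2 (boron on the terminal carbon of the former vinyl group) | C[Si](C)(C)C#C[C@]1(C)[C@@H](C(=O)OC(C)(C)C)C/C(=C/I)[C@]1(C)C(C)(C)CCB1C2CCCC1CCC2
F4 | step 12 | tert-butyl 3,3a,4,4-tetramethyl-3-[(trimethylsilyl)ethynyl]-2,3,3a,4,5,6-hexahydro-1H-indene-2-carboxylate (stereocentres as in 22) | C[Si](C)(C)C#C[C@]1(C)[C@@H](C(=O)OC(C)(C)C)CC2=CCCC(C)(C)[C@@]21C
F0 | step 10 | none | none
F5 | step 16 | tert-butyl (2S,3R,3aS)-3-(2-hydroxyethyl)-3,3a,4,4-tetramethyl-2,3,3a,4,5,6-hexahydro-1H-indene-2-carboxylate | OCC[C@]1(C)[C@@H](C(=O)OC(C)(C)C)CC2=CCCC(C)(C)[C@@]21C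
F6 | step 16 | tert-butyl (2S,3R,3aS)-3-(2-iodoethyl)-3,3a,4,4-tetramethyl-2,3,3a,4,5,6-hexahydro-1H-indene-2-carboxylate | ICC[C@]1(C)[C@@H](C(=O)OC(C)(C)C)CC2=CCCC(C)(C)[C@@]21C
F7 | step 16 | alkylzinc iodide from F6 | I[Zn]CC[C@]1(C)[C@@H](C(=O)OC(C)(C)C)CC2=CCCC(C)(C)[C@@]21C
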